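The numbers in the tables stem from a simulated flask for substances that don't exist.

Take the last reading of each earlier run and subtract it from the charge of G, the substrate; X, the reagent, was matched to it.

| flask | G | X | Q | remark | time |
|---|---|---|---|---|---|
| epsilon | 0.11 M | 1 equiv | 0.033 M | run made earlier |  |
| beta | 0.055 M | 1 equiv | 0.033 M | run made earlier |  |
| eta | 0.22 M | 1 equiv | 0.033 M | run made earlier |  |
| south-east | 0.11 M | 1.00 equiv (fed, over 80 min) | 0.0330 M | all else is in the flask from the start; the feed brings no volume worth counting | 25 h |
| north-west | 0.11 M (fed, over 5.0 h) | 1.00 equiv | 0.0330 M | all else is in the flask from the start; the feed brings no volume worth counting | 25 h |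
| west | 0.11 M | 1.00 equiv (fed, over 5.0 h) | 0.0330 M | all else is in the flask from the start; the feed brings no volume worth counting | 25 h |
| north | 0.11 M | 1.00 equiv | 0.0330 M | everything together at the start | 25 h |

| run | time / h | Z / % |
|---|---|---|
| epsilon | 2.00 | 67.0 |
| epsilon | 5.00 | 70.3 |
| epsilon | 10.0 | 70.3 |
| epsilon | 15.0 | 70.0 |
| beta | 2.00 | 2.3 |
| beta | 5.00 | 19.5 |
| beta | 10.0 | 38.6 |
| beta | 15.0 | 39.8 |
| eta | 2.00 | 85.8 |
| eta | 5.00 | 85.2 |
| eta | 10.0 | 85.8 |
| eta | 15.0 | 85.8 |

(each reading ± 0.3 percentage points)

- the numbers in the tables scatter with a standard deviation of 0.3 percentage points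
- a reading or a percentage of Z counts all its forms, free or not

* which flask leads in amount of Z, in percent of the G charged ("all alike" within 1.5 percentage points) (south-east / north-west / west / north / all alike)
* how much Z is there at the end, in percent of the G charged: south-east
* how much Z is there at the end, in percent of the G charged: north-west
* how much Z is there at the end, in percent of the G charged: west
* how much Z is there at the end, in percent of the G charged: north

What did each run lack at its last reading? At 15.0 h, I read gaps of 60.2% in beta, 30.0% in epsilon and 14.2% in eta. I set these against the toll, meaning Q charged as a fraction of G charged, 30.0% for epsilon's recipe, 60.0% for beta and 15.0% for eta. So each unit of Q cost about one unit of Z, and Z should stop near one minus the toll.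

Could a feed move the toll? The earlier runs held no feed, so I could ask just how closely the toll had held across charges. The largest departure I could read was in eta, at twice the charge, where the gap fell 0.8 percentage points short of the toll. Even that is less than the margin of 1.5 points.

Was there time? Beta, at half the charge, still rose between 10.0 h and 15.0 h, but a feed of 5.0 h leaves 20.0 h, which is longer than the 15.0 h of beta's last reading. My own figure for north was 70.0%, and with the same charges I carried it to the fed flasks.

The forecast was all alike: south-east 70%, north-west 70%, west 70%, north 70%, on the ground that “Q takes a fixed amount whatever the order of addition”.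

The flasks gave all alike: south-east 70.2%, north-west 70.0%, west 70.2%, north 70.2%.

    G + X + Z → 2 Z (k = 0.220 L² mol⁻² s⁻¹)
    G + X → Z (k = 2.40 × 10⁻⁵ L mol⁻¹ s⁻¹)
    E ⇌ Z, rate k3*(cs3 - [Z]) while solid is left; crystals form when [Z] > cs3 (solubility = 0.110 M, k = 7.60 × 10⁻⁴ s⁻¹)
    X + Q → D (k = 0.0150 L mol⁻¹ s⁻¹)

North-west ended at 70.0% against one minus the toll, 70.0%. Its D stood at 30.0% of the G charged, with X, the limiting reagent, at 0% and G at 30.0%. A neighbour of north-west, charged with Q at 11.8% of its G, has a reckoned end of 88.2%, and it gave 88.2%. North-west itself had come to rest: Z stood at 70.0% at 12.5 h, and left until 250 h it moved by 0 points, reading 70.0%.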